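**Plan**

- Ring locants used throughout (cyclohexenone of the target): C1 ketone carbon, C2 methyl-bearing alkene carbon, C3 alkene carbon carrying the 2-oxopentyl chain, C4 CH2, C5 CHOH, C6 quaternary carbon (Me, O-aroyl).
- Retrosynthesis: after the protecting groups, the ring bond C1–C6 is cut. C6 carries a methyl and an acyloxy group next to the enone carbonyl C1. This is the retron of a Markovnikov hydroacylation of a 1-(aroyloxy)vinyl group (its =CH2 becomes the methyl) by an enal, so the hindered tertiary orsellinate is never made by acylating an alcohol.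
- Further cuts: O–C6 of the enol ester (orsellinic acid + terminal alkyne); C1–O of a temporary δ-lactone that joins C1 to the C5 oxygen and fixes C1 cis to C4 on C2=C3; C3–CH2 of the side chain (Negishi); C2–C3 and C3–C4 (two Claisen condensations).
- Forward order: alkynyl β-keto ester, transfer hydrogenation, chain extension, temporary lactone ring, enol triflate, side chain, ring opening to the enal, enol ester, NHC ring closure to the cyclohexenone (the only carbocycle made), global deprotection.
- Stereochemistry: C5 from Noyori asymmetric transfer hydrogenation (catalyst control); C6 from C5 in the ring closure (substrate control, allylic 1,2-strain); the C2=C3 geometry from the lactone ring.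

Key step: step 14

Remark on the chemistry: the tert-butyl β-keto ester made in step 3 is carried as a mixture of epimers at its methyl-bearing carbon (this carbon becomes sp2 in step 4), and the β-keto lactone of step 4 is written as its enol.

**Route**

Step 1
Reactants: 1 ethyl 3-(trimethylsilyl)propiolate; 2 ethyl acetate
Product: 4 ethyl 3-oxo-5-(trimethylsilyl)pent-4-ynoate, via lithium enolate 3 (not isolated)
Conditions: 2, LiN(iPr)2 (2.2 equiv each), THF, −78 °C; then 1, −78 to −40 °C; aq. NH4Cl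
Reagents that add atoms: none
Why: Crossed Claisen condensation, in which the hard lithium enolate should attack the ester carbonyl of 1 (the silyl group shields the alkyne carbon from conjugate addition) and the product is protected in the flask as its enolate; no stereocentre is formed.

Step 2
Reactants: 4 ethyl 3-oxo-5-(trimethylsilyl)pent-4-ynoate
Product: 5 ethyl (3S)-3-hydroxy-5-(trimethylsilyl)pent-4-ynoate
Conditions: RuCl(p-cymene)[(S,S)-TsDPEN] (1 mol%), HCO2H/Et3N (5:2), CH2Cl2, rt
Reagents that add atoms: none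
Why: Noyori asymmetric transfer hydrogenation of an alkynyl ketone, in which the alkyne takes the place of the aryl group of an aryl ketone, so the (S,S) catalyst should give the (S)-propargylic alcohol and set C5 of the target by catalyst control.

Step 3
Reactants: 5 ethyl (3S)-3-hydroxy-5-(trimethylsilyl)pent-4-ynoate; 6 tert-butyl propionate
Product: 8 tert-butyl (5S)-5-hydroxy-2-methyl-3-oxo-7-(trimethylsilyl)hept-6-ynoate, via lithium enolate 7 (not isolated)
Conditions: 6, LiN(iPr)2 (3.5 equiv each), THF, −78 °C; then 5, −78 to −30 °C; aq. NH4Cl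
Reagents that add atoms: none
Why: Claisen condensation of an excess of ester enolate on a β-hydroxy ester (the alkoxide formed first protects the carbinol, so C5 is untouched), the standard entry to δ-hydroxy-β-keto esters; the new methyl-bearing centre forms as a mixture and is removed in step 4.

Step 4
Reactants: 8 tert-butyl (5S)-5-hydroxy-2-methyl-3-oxo-7-(trimethylsilyl)hept-6-ynoate
Product: 9 (6S)-4-hydroxy-3-methyl-6-[(trimethylsilyl)ethynyl]-5,6-dihydro-2H-pyran-2-one
Conditions: CF3CO2H/CH2Cl2 (1:4), 0 °C to rt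
Reagents that add atoms: none
Why: Acid-mediated cleavage of the tert-butyl ester with lactonisation of the δ-hydroxy-β-keto ester should give the six-membered β-keto lactone (enol form), a temporary ring that ties C1 to the C5 oxygen; C5 is not touched.

Step 5
Reactants: 9 (6S)-4-hydroxy-3-methyl-6-[(trimethylsilyl)ethynyl]-5,6-dihydro-2H-pyran-2-one
Product: 10 (2S)-5-methyl-6-oxo-2-[(trimethylsilyl)ethynyl]-3,6-dihydro-2H-pyran-4-yl trifluoromethanesulfonate
Conditions: Tf2O, Et3N, CH2Cl2, −78 °C
Reagents that add atoms: trifluoromethanesulfonic anhydride (Tf2O), O=S(=O)(OS(=O)(=O)C(F)(F)F)C(F)(F)F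
Why: O-sulfonylation of the vinylogous acid gives the enol triflate for cross-coupling, with C1 and C4 held cis on the future C2=C3 bond by the ring.

Step 6
Reactants: 11 1-bromopentan-2-one
Product: 12 2-(bromomethyl)-2-propyl-1,3-dioxolane
Conditions: HOCH2CH2OH, TsOH·H2O (cat.), toluene, reflux, Dean–Stark trap
Reagents that add atoms: ethane-1,2-diol (ethylene glycol), OCCO
Why: Acid-catalysed ketalisation of an α-bromo ketone with azeotropic removal of water masks the side-chain ketone before metalation.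

Step 7
Reactants: 10 (2S)-5-methyl-6-oxo-2-[(trimethylsilyl)ethynyl]-3,6-dihydro-2H-pyran-4-yl trifluoromethanesulfonate; 12 2-(bromomethyl)-2-propyl-1,3-dioxolane
Product: 14 (6S)-3-methyl-4-[(2-propyl-1,3-dioxolan-2-yl)methyl]-6-[(trimethylsilyl)ethynyl]-5,6-dihydro-2H-pyran-2-one, via alkylzinc bromide 13 (not isolated)
Conditions: 12, Zn dust, LiCl, THF, 50 °C; then 10, Pd(PPh3)4 (5 mol%), THF, rt to 40 °C
Reagents that add atoms: none
Why: Negishi coupling of a β-keto-lactone enol triflate with a primary alkylzinc halide that has no β-hydrogen (its lower homologue, (1,3-dioxolan-2-ylmethyl)zinc bromide, is a stable and widely used reagent); the ring alkene keeps its geometry.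

Step 8
Reactants: 14 (6S)-3-methyl-4-[(2-propyl-1,3-dioxolan-2-yl)methyl]-6-[(trimethylsilyl)ethynyl]-5,6-dihydro-2H-pyran-2-one
Product: 15 (2E,5S)-5-hydroxy-N-methoxy-N,2-dimethyl-3-[(2-propyl-1,3-dioxolan-2-yl)methyl]-7-(trimethylsilyl)hept-2-en-6-ynamide
Conditions: MeNHOMe, AlMe3, CH2Cl2, 0 °C to rt; aq. potassium sodium tartrate
Reagents that add atoms: N,O-dimethylhydroxylamine, CNOC
Why: Aluminium-amide (Weinreb) aminolysis cleaves the lactone at the acyl–oxygen bond, so the temporary ring opens with the C1 carbonyl left cis to C4 (2E by the sequence rules) and C5 unchanged.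

Step 9
Reactants: 15 (2E,5S)-5-hydroxy-N-methoxy-N,2-dimethyl-3-[(2-propyl-1,3-dioxolan-2-yl)methyl]-7-(trimethylsilyl)hept-2-en-6-ynamide
Product: 16 (2E,5S)-5-[(tert-butyldimethylsilyl)oxy]-N-methoxy-N,2-dimethyl-3-[(2-propyl-1,3-dioxolan-2-yl)methyl]-7-(trimethylsilyl)hept-2-en-6-ynamide
Conditions: TBSCl, imidazole, DMF, rt
Reagents that add atoms: tert-butyldimethylsilyl chloride (TBSCl), CC(C)(C)[Si](C)(C)Cl
Why: Standard silylation of the secondary propargylic alcohol stops relactonisation and installs the C5 protecting group for the later steps.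

Step 10
Reactants: 16 (2E,5S)-5-[(tert-butyldimethylsilyl)oxy]-N-methoxy-N,2-dimethyl-3-[(2-propyl-1,3-dioxolan-2-yl)methyl]-7-(trimethylsilyl)hept-2-en-6-ynamide
Product: 17 (2E,5S)-5-[(tert-butyldimethylsilyl)oxy]-N-methoxy-N,2-dimethyl-3-[(2-propyl-1,3-dioxolan-2-yl)methyl]hept-2-en-6-ynamide
Conditions: K2CO3 (0.2 equiv), MeOH, 0 °C to rt
Reagents that add atoms: none
Why: Base-catalysed methanolysis of the C(sp)–Si bond frees the terminal alkyne, while the O-silyl ether, the Weinreb amide and the ketal are stable to these conditions.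

Step 11
Reactants: 17 (2E,5S)-5-[(tert-butyldimethylsilyl)oxy]-N-methoxy-N,2-dimethyl-3-[(2-propyl-1,3-dioxolan-2-yl)methyl]hept-2-en-6-ynamide
Product: 18 (2E,5S)-5-[(tert-butyldimethylsilyl)oxy]-2-methyl-3-[(2-propyl-1,3-dioxolan-2-yl)methyl]hept-2-en-6-ynal
Conditions: iBu2AlH, THF, −78 to −40 °C; aq. potassium sodium tartrate
Reagents that add atoms: none
Why: Weinreb amides are reduced by iBu2AlH to aldehydes without over-reduction, which should give the tetrasubstituted enal with its geometry (formyl group cis to C4) intact.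

Step 12
Reactants: 19 orsellinic acid (2,4-dihydroxy-6-methylbenzoic acid)
Product: 21 2,4-bis(methoxymethoxy)-6-methylbenzoic acid, via methoxymethyl ester 20 (not isolated)
Conditions: NaH, MOMCl, DMF, 0 °C to rt; then aq. NaOH, MeOH, rt; HCl to pH 4 at 0 °C
Reagents that add atoms: chloromethyl methyl ether (MOMCl), COCCl
Why: Williamson-type alkylation of both phenols and the carboxylate, then saponification of the labile methoxymethyl ester, gives an acid whose phenol protection is stable to base and to carbenes and is removed by acid.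

Step 13
Reactants: 18 (2E,5S)-5-[(tert-butyldimethylsilyl)oxy]-2-methyl-3-[(2-propyl-1,3-dioxolan-2-yl)methyl]hept-2-en-6-ynal; 21 2,4-bis(methoxymethoxy)-6-methylbenzoic acid
Product: 22 (3S,5E)-3-[(tert-butyldimethylsilyl)oxy]-6-methyl-7-oxo-5-[(2-propyl-1,3-dioxolan-2-yl)methyl]hepta-1,5-dien-2-yl 2,4-bis(methoxymethoxy)-6-methylbenzoate
Conditions: [RuCl2(p-cymene)]2 (2 mol%), tri(2-furyl)phosphine (8 mol%), Na2CO3 (5 mol%), toluene, 50 °C
Reagents that add atoms: none
Why: Ruthenium-catalysed Markovnikov addition of a carboxylic acid to a terminal alkyne gives the 1,1-disubstituted enol ester, so the hindered C6–O–acyl bond is made by adding O–H across the alkyne and not by acylating a tertiary alcohol; C5 is untouched.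

Step 14
Reactants: 22 (3S,5E)-3-[(tert-butyldimethylsilyl)oxy]-6-methyl-7-oxo-5-[(2-propyl-1,3-dioxolan-2-yl)methyl]hepta-1,5-dien-2-yl 2,4-bis(methoxymethoxy)-6-methylbenzoate
Product: 24 (1R,6S)-6-[(tert-butyldimethylsilyl)oxy]-1,3-dimethyl-2-oxo-4-[(2-propyl-1,3-dioxolan-2-yl)methyl]cyclohex-3-en-1-yl 2,4-bis(methoxymethoxy)-6-methylbenzoate, via Breslow intermediate 23 (not isolated)
Conditions: 3-(2,6-diisopropylphenyl)-5,6,7,8-tetrahydro-4H-cyclohepta[d][1,3]thiazol-3-ium perchlorate (20 mol%), KN(SiMe3)2 (18 mol%), 1,4-dioxane (0.02 M), rt, then 22, 90 °C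
Reagents that add atoms: none
Why: Proposed new method: the thiazol-2-ylidene adds to the formyl group of 22 and, after proton shift, gives the Breslow enaminol 23, whose nucleophilic carbon (the future C1) bonds to the oxygen-bearing alkene carbon (C6) while its O–H hydrogen passes to the terminal CH2 through a concerted, Conia-ene-like five-membered transition state, so that the =CH2 becomes the C6 methyl group and release of the carbene unveils the C1 ketone. The closest known reaction type is the NHC-catalysed intramolecular hydroacylation of unactivated 1,1-disubstituted alkenes by aromatic aldehydes, which likewise closes six-membered ketones with a quaternary α-carbon; an enal as donor and an enol ester as acceptor go beyond it, but the polarity is matched, because an enol ester is basic at CH2 and electrophilic at the oxygen-bearing carbon. The cyclohexenone closes in the 6-exo-trig mode, which requires C1 cis to C4 on the C2=C3 bond (secured by the temporary lactone of steps 4 to 8) and is favoured over the 7-endo alternative by both ring size and polarity. C6 is set by substrate control from C5: allylic 1,2-strain with the bulky aroyloxy group disfavours the rotamer about C5–C6 in which that group lies between C4 and OTBS, and the two remaining rotamers (C–OTBS antiperiplanar to the C–O bond of the aroyloxy group, or antiperiplanar to the incoming C1) both place the aroyloxy group trans to OTBS, that is (1R,6S) in 24. The step needs chemoselectivity for C–C bond formation over transfer of the aroyl group to the carbene and over base-induced scrambling of the enal: the ortho-methyl and ortho-OMOM groups shield the ester carbonyl as in a mesitoate, the carbene is generated with less base than azolium salt, and the ketal leaves the acyl anion no ketone for a competing five-membered benzoin closure.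

Step 15
Reactants: 24 (1R,6S)-6-[(tert-butyldimethylsilyl)oxy]-1,3-dimethyl-2-oxo-4-[(2-propyl-1,3-dioxolan-2-yl)methyl]cyclohex-3-en-1-yl 2,4-bis(methoxymethoxy)-6-methylbenzoate
Product: 25 talarophilone, (1R,6S)-6-hydroxy-1,3-dimethyl-2-oxo-4-(2-oxopentyl)cyclohex-3-en-1-yl 2,4-dihydroxy-6-methylbenzoate
Conditions: 3 M aq. HCl/THF (1:2), 40 °C
Reagents that add atoms: water, O
Why: Aqueous acid should hydrolyse the two phenolic MOM acetals, the silyl ether and the dioxolane in one operation; no base is present, so acyl migration to the freed C5 hydroxyl and vinylogous elimination are avoided, and neither stereocentre is affected.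

**Compound list**

1 | ethyl 3-(trimethylsilyl)propiolate | CCOC(=O)C#C[Si](C)(C)C | starting material
2 | ethyl acetate | CCOC(C)=O | starting material
3 | lithium enolate of ethyl acetate (lithium 1-ethoxyethenolate) | C=C(O[Li])OCC | intermediate
4 | ethyl 3-oxo-5-(trimethylsilyl)pent-4-ynoate | CCOC(=O)CC(=O)C#C[Si](C)(C)C | intermediate
5 | ethyl (3S)-3-hydroxy-5-(trimethylsilyl)pent-4-ynoate | CCOC(=O)C[C@H](O)C#C[Si](C)(C)C | intermediate
6 | tert-butyl propionate | CCC(=O)OC(C)(C)C | starting material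
7 | lithium enolate of tert-butyl propionate (lithium 1-tert-butoxyprop-1-en-1-olate) | CC=C(O[Li])OC(C)(C)C | intermediate
8 | tert-butyl (5S)-5-hydroxy-2-methyl-3-oxo-7-(trimethylsilyl)hept-6-ynoate (mixture at C2) | CC(C(=O)C[C@H](O)C#C[Si](C)(C)C)C(=O)OC(C)(C)C | intermediate
9 | (6S)-4-hydroxy-3-methyl-6-[(trimethylsilyl)ethynyl]-5,6-dihydro-2H-pyran-2-one | C[Si](C)(C)C#C[C@@H]1CC(O)=C(C)C(=O)O1 | intermediate
10 | (2S)-5-methyl-6-oxo-2-[(trimethylsilyl)ethynyl]-3,6-dihydro-2H-pyran-4-yl trifluoromethanesulfonate | C[Si](C)(C)C#C[C@@H]1CC(OS(=O)(=O)C(F)(F)F)=C(C)C(=O)O1 | intermediate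
11 | 1-bromopentan-2-one | CCCC(=O)CBr | starting material
12 | 2-(bromomethyl)-2-propyl-1,3-dioxolane | CCCC1(CBr)OCCO1 | intermediate
13 | [(2-propyl-1,3-dioxolan-2-yl)methyl]zinc bromide | CCCC1(C[Zn]Br)OCCO1 | intermediate
14 | (6S)-3-methyl-4-[(2-propyl-1,3-dioxolan-2-yl)methyl]-6-[(trimethylsilyl)ethynyl]-5,6-dihydro-2H-pyran-2-one | C[Si](C)(C)C#C[C@@H]1CC(CC2(CCC)OCCO2)=C(C)C(=O)O1 | intermediate
15 | (2E,5S)-5-hydroxy-N-methoxy-N,2-dimethyl-3-[(2-propyl-1,3-dioxolan-2-yl)methyl]-7-(trimethylsilyl)hept-2-en-6-ynamide | CON(C)C(=O)/C(C)=C(/CC1(CCC)OCCO1)C[C@H](O)C#C[Si](C)(C)C | intermediate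
16 | (2E,5S)-5-[(tert-butyldimethylsilyl)oxy]-N-methoxy-N,2-dimethyl-3-[(2-propyl-1,3-dioxolan-2-yl)methyl]-7-(trimethylsilyl)hept-2-en-6-ynamide | CON(C)C(=O)/C(C)=C(/CC1(CCC)OCCO1)C[C@H](O[Si](C)(C)C(C)(C)C)C#C[Si](C)(C)C | intermediate
17 | (2E,5S)-5-[(tert-butyldimethylsilyl)oxy]-N-methoxy-N,2-dimethyl-3-[(2-propyl-1,3-dioxolan-2-yl)methyl]hept-2-en-6-ynamide | CON(C)C(=O)/C(C)=C(/CC1(CCC)OCCO1)C[C@H](O[Si](C)(C)C(C)(C)C)C#C | intermediate
18 | (2E,5S)-5-[(tert-butyldimethylsilyl)oxy]-2-methyl-3-[(2-propyl-1,3-dioxolan-2-yl)methyl]hept-2-en-6-ynal | O=C/C(C)=C(/CC1(CCC)OCCO1)C[C@H](O[Si](C)(C)C(C)(C)C)C#C | intermediate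
19 | orsellinic acid (2,4-dihydroxy-6-methylbenzoic acid) | Cc1cc(O)cc(O)c1C(=O)O | starting material
20 | methoxymethyl 2,4-bis(methoxymethoxy)-6-methylbenzoate | COCOC(=O)c1c(C)cc(OCOC)cc1OCOC | intermediate
21 | 2,4-bis(methoxymethoxy)-6-methylbenzoic acid | Cc1cc(OCOC)cc(OCOC)c1C(=O)O | intermediate
22 | (3S,5E)-3-[(tert-butyldimethylsilyl)oxy]-6-methyl-7-oxo-5-[(2-propyl-1,3-dioxolan-2-yl)methyl]hepta-1,5-dien-2-yl 2,4-bis(methoxymethoxy)-6-methylbenzoate | O=C/C(C)=C(/CC1(CCC)OCCO1)C[C@H](O[Si](C)(C)C(C)(C)C)C(=C)OC(=O)c1c(C)cc(OCOC)cc1OCOC | intermediate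
23 | Breslow intermediate: (3S,5E)-3-[(tert-butyldimethylsilyl)oxy]-7-hydroxy-6-methyl-7-[3-(2,6-diisopropylphenyl)-5,6,7,8-tetrahydro-4H-cyclohepta[d][1,3]thiazol-2(3H)-ylidene]-5-[(2-propyl-1,3-dioxolan-2-yl)methyl]hepta-1,5-dien-2-yl 2,4-bis(methoxymethoxy)-6-methylbenzoate | CC(C)c1cccc(C(C)C)c1N1C(=C(O)/C(C)=C(/CC3(CCC)OCCO3)C[C@H](O[Si](C)(C)C(C)(C)C)C(=C)OC(=O)c3c(C)cc(OCOC)cc3OCOC)SC2=C1CCCCC2 | intermediate
24 | (1R,6S)-6-[(tert-butyldimethylsilyl)oxy]-1,3-dimethyl-2-oxo-4-[(2-propyl-1,3-dioxolan-2-yl)methyl]cyclohex-3-en-1-yl 2,4-bis(methoxymethoxy)-6-methylbenzoate | CCCC1(CC2=C(C)C(=O)[C@](C)(OC(=O)c3c(C)cc(OCOC)cc3OCOC)[C@@H](O[Si](C)(C)C(C)(C)C)C2)OCCO1 | intermediate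
25 | talarophilone, (1R,6S)-6-hydroxy-1,3-dimethyl-2-oxo-4-(2-oxopentyl)cyclohex-3-en-1-yl 2,4-dihydroxy-6-methylbenzoate | CCCC(=O)CC1=C(C)C(=O)[C@](C)(OC(=O)c2c(C)cc(O)cc2O)[C@@H](O)C1 | target

**Step count and risks**

Total step count: 15. Longest linear sequence: 13 steps (steps 1 to 5, 7 to 11, 13 to 15).

Steps most likely to fail:

1. Step 14 (proposed new method). What may go wrong: transfer of the aroyl group from the enol ester to the carbene, which consumes the catalyst; base-induced isomerisation or deconjugation of the enal before ring closure; or poor facial selectivity at C6. Fallback by known chemistry, setting out from 18 and coming back to the route at 25: the terminal alkyne of 18 is hydrated with (IPr)AuCl/AgSbF6 (IPr = 1,3-bis(2,6-diisopropylphenyl)imidazol-2-ylidene) in wet 1,4-dioxane to the keto aldehyde (2E,5S)-5-[(tert-butyldimethylsilyl)oxy]-2-methyl-6-oxo-3-[(2-propyl-1,3-dioxolan-2-yl)methyl]hept-2-enal F1. An intramolecular crossed aldehyde–ketone benzoin reaction (aminoindanol-derived N-pentafluorophenyl triazolium tetrafluoroborate, Et3N, toluene, rt) then closes the same C1–C6 bond to the tertiary α-ketol (5S,6R)-5-[(tert-butyldimethylsilyl)oxy]-6-hydroxy-2,6-dimethyl-3-[(2-propyl-1,3-dioxolan-2-yl)methyl]cyclohex-2-en-1-one F2. The catalyst antipode that places the new hydroxyl trans to OTBS is used, because a Felkin-type substrate bias is expected to favour the cis diol. In parallel, 19 is converted with acetone, (CF3CO)2O and CF3CO2H into its acetonide 7-hydroxy-2,2,5-trimethyl-4H-1,3-benzodioxin-4-one F3, and with MOMCl/iPr2NEt into 7-(methoxymethoxy)-2,2,5-trimethyl-4H-1,3-benzodioxin-4-one F4. Irradiation at 300 nm (or heating) of F4 with F2 should release a quinoketene that is trapped by the hindered tertiary hydroxyl, giving (1R,6S)-6-[(tert-butyldimethylsilyl)oxy]-1,3-dimethyl-2-oxo-4-[(2-propyl-1,3-dioxolan-2-yl)methyl]cyclohex-3-en-1-yl 2-hydroxy-4-(methoxymethoxy)-6-methylbenzoate F5. The conditions of step 15 then convert F5 into 25.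

2. Step 13. What may go wrong: slow addition of the di-ortho-substituted acid, anti-Markovnikov addition through a vinylidene pathway, or isomerisation of the enal on heating. Fallback, setting out from 17 and coming back at 22: gold-catalysed hydration of 17 ((IPr)AuCl/AgSbF6, wet 1,4-dioxane) gives the methyl ketone (2E,5S)-5-[(tert-butyldimethylsilyl)oxy]-N-methoxy-N,2-dimethyl-6-oxo-3-[(2-propyl-1,3-dioxolan-2-yl)methyl]hept-2-enamide F6. Acid 21 is converted with 1-chloro-N,N,2-trimethylprop-1-en-1-amine into 2,4-bis(methoxymethoxy)-6-methylbenzoyl chloride F7. The kinetic potassium enolate of F6 (KN(SiMe3)2, THF, −78 °C, deprotonation at the methyl group) is O-acylated by F7 to the enol ester (3S,5E)-3-[(tert-butyldimethylsilyl)oxy]-7-[methoxy(methyl)amino]-6-methyl-7-oxo-5-[(2-propyl-1,3-dioxolan-2-yl)methyl]hepta-1,5-dien-2-yl 2,4-bis(methoxymethoxy)-6-methylbenzoate F8. Cp2Zr(H)Cl then reduces the Weinreb amide of F8 to the aldehyde 22 without touching the aryl ester.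

3. Step 7. What may go wrong: sluggish zinc insertion into the neopentyl-type bromide, or β-alkoxide elimination from the zinc reagent or from the alkylpalladium intermediate. Fallback, setting out from 10 and coming back at 14: Sonogashira coupling of 10 with pent-1-yne (PdCl2(PPh3)2, CuI, Et3N, THF) gives (6S)-3-methyl-4-(pent-1-yn-1-yl)-6-[(trimethylsilyl)ethynyl]-5,6-dihydro-2H-pyran-2-one F9. Gold-catalysed hydration ((IPr)AuCl/AgSbF6, wet 1,4-dioxane), in which water should add to the alkyne carbon remote from the electron-poor lactone alkene, gives (6S)-3-methyl-4-(2-oxopentyl)-6-[(trimethylsilyl)ethynyl]-5,6-dihydro-2H-pyran-2-one F10. Ketalisation with Me3SiOCH2CH2OSiMe3 and Me3SiOTf (cat.) in CH2Cl2 at −78 °C gives 14.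

Further compounds

F1 | step 14 | (2E,5S)-5-[(tert-butyldimethylsilyl)oxy]-2-methyl-6-oxo-3-[(2-propyl-1,3-dioxolan-2-yl)methyl]hept-2-enal | O=C/C(C)=C(/CC1(CCC)OCCO1)C[C@H](O[Si](C)(C)C(C)(C)C)C(C)=O
F2 | step 14 | (5S,6R)-5-[(tert-butyldimethylsilyl)oxy]-6-hydroxy-2,6-dimethyl-3-[(2-propyl-1,3-dioxolan-2-yl)methyl]cyclohex-2-en-1-one | CCCC1(CC2=C(C)C(=O)[C@](C)(O)[C@@H](O[Si](C)(C)C(C)(C)C)C2)OCCO1
F3 | step 14 | 7-hydroxy-2,2,5-trimethyl-4H-1,3-benzodioxin-4-one | Cc1cc(O)cc2OC(C)(C)OC(=O)c12
F4 | step 14 | 7-(methoxymethoxy)-2,2,5-trimethyl-4H-1,3-benzodioxin-4-one | Cc1cc(OCOC)cc2OC(C)(C)OC(=O)c12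
F5 | step 14 | (1R,6S)-6-[(tert-butyldimethylsilyl)oxy]-1,3-dimethyl-2-oxo-4-[(2-propyl-1,3-dioxolan-2-yl)methyl]cyclohex-3-en-1-yl 2-hydroxy-4-(methoxymethoxy)-6-methylbenzoate | CCCC1(CC2=C(C)C(=O)[C@](C)(OC(=O)c3c(C)cc(OCOC)cc3O)[C@@H](O[Si](C)(C)C(C)(C)C)C2)OCCO1
F6 | step 13 | (2E,5S)-5-[(tert-butyldimethylsilyl)oxy]-N-methoxy-N,2-dimethyl-6-oxo-3-[(2-propyl-1,3-dioxolan-2-yl)methyl]hept-2-enamide | CON(C)C(=O)/C(C)=C(/CC1(CCC)OCCO1)C[C@H](O[Si](C)(C)C(C)(C)C)C(C)=O
F7 | step 13 | 2,4-bis(methoxymethoxy)-6-methylbenzoyl chloride | Cc1cc(OCOC)cc(OCOC)c1C(=O)Cl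
F8 | step 13 | (3S,5E)-3-[(tert-butyldimethylsilyl)oxy]-7-[methoxy(methyl)amino]-6-methyl-7-oxo-5-[(2-propyl-1,3-dioxolan-2-yl)methyl]hepta-1,5-dien-2-yl 2,4-bis(methoxymethoxy)-6-methylbenzoate | CON(C)C(=O)/C(C)=C(/CC1(CCC)OCCO1)C[C@H](O[Si](C)(C)C(C)(C)C)C(=C)OC(=O)c1c(C)cc(OCOC)cc1OCOC
F9 | step 7 | (6S)-3-methyl-4-(pent-1-yn-1-yl)-6-[(trimethylsilyl)ethynyl]-5,6-dihydro-2H-pyran-2-one | C[Si](C)(C)C#C[C@@H]1CC(C#CCCC)=C(C)C(=O)O1
F10 | step 7 | (6S)-3-methyl-4-(2-oxopentyl)-6-[(trimethylsilyl)ethynyl]-5,6-dihydro-2H-pyran-2-one | C[Si](C)(C)C#C[C@@H]1CC(CC(=O)CCC)=C(C)C(=O)O1
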